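**Retrosynthetic overview**

1. Feature used: in the seven-membered ring (C1, C10, C9, C8, C7, C6, C5) the methylene C7 lies between the oxygen-bearing C6 and the epoxide carbon C8. With C6 as a ketone and C8=C9 as an alkene, C7 is an enolisable methyl carbon and C8 the carbon of a Z-alkenyl iodide.
2. Target ⇐ phenol release, C6 acylation, C6–OH-directed epoxidation, C4–OH-directed ketone reduction and desilylation ⇐ bicyclic 6-ketone, whose seven-membered ring is closed last, at C7–C8, by palladium-catalysed enolate/alkenyl iodide coupling.
3. Cyclisation substrate (cyclopentyl methyl ketone with the iodobutenyl chain on C1) ⇐ Weinreb amide ⇐ Wolff ring contraction of a 2,2-disubstituted diazocyclohexanone, the ring carbonyl carbon being pushed out as C6.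
4. Diazo ketone ⇐ axial alkylation of a menthone-type enolate with (Z)-1-bromo-3-iodobut-2-ene (C1 set against C4) ⇐ (S)-terpinen-4-ol, which supplies C1–C6, C15, the isopropyl group and the C4 configuration.
5. Ring order: six-membered ring (chiral pool) → five-membered ring (ring contraction) → seven-membered ring (key step) → epoxide.

Key step: step 11

Remark: (S)-(+)-terpinen-4-ol is assumed to be bought in high enantiomeric purity; its carbinol carbon becomes C4 and is the only source of absolute configuration.
Remark: daucane numbering is used for all intermediates (C1 quaternary carbon with methyl C15, C4 carbinol, C5 ring-fusion CH, C6 oxygen-bearing carbon, C8=C9 alkene).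

**Route**

Step 1
Reactants: 1 but-2-yn-1-ol
Product: 3 (Z)-3-iodobut-2-en-1-ol, via alkenylaluminate 2 (not isolated)
Conditions: NaAlH2(OCH2CH2OMe)2, Et2O, 0 °C to rt; then iodine, −78 °C
Reagents that add atoms: iodine, [I][I]
Why: Hydroxyl-directed trans-hydroalumination of the propargylic alcohol puts aluminium on C3 in a five-membered aluminate, and iodinolysis of the C–Al bond with retention gives only the Z-iodoalkene.

Step 2
Reactants: 3 (Z)-3-iodobut-2-en-1-ol
Product: 4 (Z)-1-bromo-3-iodobut-2-ene
Conditions: CBr4, PPh3, CH2Cl2, 0 °C
Reagents that add atoms: carbon tetrabromide, BrC(Br)(Br)Br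
Why: Appel bromination replaces the primary allylic hydroxyl by SN2 at the CH2 group and leaves the Z-alkenyl iodide untouched.

Step 3
Reactants: 5 (S)-terpinen-4-ol
Product: 6 (S)-1-isopropyl-4-methyl-1-(triethylsilyloxy)cyclohex-3-ene
Conditions: Et3SiOTf, 2,6-lutidine, CH2Cl2, −78 °C to 0 °C
Reagents that add atoms: triethylsilyl trifluoromethanesulfonate, CC[Si](CC)(CC)OS(=O)(=O)C(F)(F)F
Why: Silylation of the hindered tertiary alcohol with a silyl triflate and a non-nucleophilic base protects the future C4 oxygen without touching the carbinol centre.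

Step 4
Reactants: 6 (S)-1-isopropyl-4-methyl-1-(triethylsilyloxy)cyclohex-3-ene
Product: 8 (5S)-2-methyl-5-isopropyl-5-(triethylsilyloxy)cyclohexan-1-ol (mixture at the two new centres), via alkylborane 7 (not isolated)
Conditions: BH3·THF, THF, 0 °C to rt; then NaOH, H2O2, H2O, 0 °C to rt
Reagents that add atoms: hydrogen peroxide, OO
Why: Hydroboration–oxidation (syn, anti-Markovnikov) puts oxygen on the alkene CH (future C6) and hydrogen on the methyl-bearing carbon (C1); the two new centres need no control because C6 is oxidised in step 5 and C1 is flattened in step 6.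

Step 5
Reactants: 8 (5S)-2-methyl-5-isopropyl-5-(triethylsilyloxy)cyclohexan-1-ol
Product: 9 (5S)-2-methyl-5-isopropyl-5-(triethylsilyloxy)cyclohexan-1-one (C2 epimers)
Conditions: Dess–Martin periodinane, NaHCO3, CH2Cl2, rt
Reagents that add atoms: none
Why: Dess–Martin oxidation converts the secondary alcohol into the ketone under buffered conditions that spare the tertiary silyl ether.

Step 6
Reactants: 9 (5S)-2-methyl-5-isopropyl-5-(triethylsilyloxy)cyclohexan-1-one
Product: 10 (S)-2-methyl-5-isopropyl-5-(triethylsilyloxy)-1-(trimethylsilyloxy)cyclohex-1-ene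
Conditions: Me3SiCl, NaI, Et3N, MeCN, rt
Reagents that add atoms: chlorotrimethylsilane, C[Si](C)(C)Cl
Why: Enol silylation with iodotrimethylsilane made in situ is equilibrating, so the tetrasubstituted C1=C6 enol ether should dominate (the other isomer would sit next to quaternary C4), and no free C5 enolate that could expel the β-silyloxy group is formed.

Step 7
Reactants: 10 (S)-2-methyl-5-isopropyl-5-(triethylsilyloxy)-1-(trimethylsilyloxy)cyclohex-1-ene; 4 (Z)-1-bromo-3-iodobut-2-ene
Product: 12 (2R,5S)-2-[(Z)-3-iodobut-2-enyl]-2-methyl-5-isopropyl-5-(triethylsilyloxy)cyclohexan-1-one, via lithium enolate 11 (not isolated)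
Conditions: MeLi (1.0 equiv), THF, 0 °C to rt; then 4, DMPU, −78 °C to −20 °C
Reagents that add atoms: none
Why: Methyllithium cleaves the O–SiMe3 bond to the regiodefined lithium enolate, which is C-alkylated (SN2) by the allylic bromide to form quaternary C1; in the half-chair with the C4 isopropyl group equatorial and the silyloxy group axial the electrophile should enter axially at C1 on the face opposite the silyloxy group, as in alkylations of dihydrocarvone-type enolates, which puts the butenyl chain cis to isopropyl and C15 cis to the C4 oxygen.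

Step 8
Reactants: 12 (2R,5S)-2-[(Z)-3-iodobut-2-enyl]-2-methyl-5-isopropyl-5-(triethylsilyloxy)cyclohexan-1-one
Product: 14 6-diazo derivative of 12 (diazo group at C5 of the daucane numbering), via trifluoroacetyl ketone 13 (not isolated)
Conditions: LiN(SiMe3)2, THF, −78 °C, then CF3CO2CH2CF3; then MeSO2N3, Et3N, H2O (1 equiv), MeCN, rt
Reagents that add atoms: methanesulfonyl azide, CS(=O)(=O)N=[N+]=[N-]; 2,2,2-trifluoroethyl trifluoroacetate, FC(F)(F)COC(=O)C(F)(F)F (its acyl group stays only in 13)
Why: Detrifluoroacetylative diazo transfer (Regitz type): C5 is the only enolisable position of 12, the enolate is acylated at −78 °C before β-elimination of the silyloxy group can occur, and the activated diketone takes the diazo group from the sulfonyl azide with loss of the trifluoroacetyl group.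

Step 9
Reactants: 14 diazo ketone
Product: 16 N-methoxy-N-methyl-2-[(Z)-3-iodobut-2-enyl]-2-methyl-5-isopropyl-5-(triethylsilyloxy)cyclopentane-1-carboxamide (C1 and C4 as in 12; both C5 epimers), via ketene 15 (not isolated)
Conditions: hν (365 nm), MeNHOMe, THF, rt
Reagents that add atoms: N,O-dimethylhydroxylamine, CNOC
Why: Photochemical Wolff rearrangement: loss of N2 from the s-cis-locked cyclic diazo ketone with 1,2-shift of quaternary C1 from C6 to C5 (retention at C1) contracts the ring to a ketene that the amine captures as the Weinreb amide; C5 is protonated without control, and 365 nm light is absorbed by the diazo ketone but not by the alkenyl iodide.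

Step 10
Reactants: 16 Weinreb amide
Product: 18 1-{(1R,2R,5R)-2-[(Z)-3-iodobut-2-enyl]-2-methyl-5-isopropyl-5-(triethylsilyloxy)cyclopentyl}ethanone, via epimeric methyl ketone 17 (not isolated)
Conditions: MeMgBr, THF, 0 °C to rt; aq. NH4Cl; then K2CO3, MeOH, rt
Reagents that add atoms: methylmagnesium bromide, C[Mg]Br
Why: Weinreb ketone synthesis (the chelated magnesium adduct stops at the ketone and MeMgBr does not exchange with the alkenyl iodide), followed by carbonate-mediated enolisation in methanol, where fast reprotonation should let C5 settle with the acetyl group trans to the isopropyl group and the butenyl chain (cis to C4–O and C15) before the silyloxy group is eliminated.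

Step 11
Reactants: 18 trans-configured cyclopentyl methyl ketone
Product: 19 bicyclic 6-ketone 4-O-triethylsilyl ether (trans-fused dauc-8-en-6-one)
Conditions: Pd2(dba)3 (5 mol %), XPhos (12 mol %), K3PO4, toluene (0.01 M), 80 °C
Reagents that add atoms: none
Why: Zerovalent palladium inserts into the C8–I bond with retention of the Z geometry, K3PO4 generates the methyl-ketone enolate, which replaces iodide on divalent palladium and binds through C7, and reductive elimination forms C7–C8 and returns zerovalent palladium. The closest known reaction type is the palladium-catalysed intramolecular α-alkenylation of ketones with alkenyl halides (the enolate variant of Buchwald–Hartwig coupling), used for five- to seven-membered carbocycles. The seven-membered ring closes by reductive elimination from an eight-membered palladacycle with the enolate C6=C7 bond inside the new ring (7-enolendo mode), and the Z-iodide delivers the cis C8=C9 bond directly in the β,γ-position, so no deconjugation is needed. No stereocentre is formed; C1, C4 and C5 are carried through, and C5 should stay trans-fused because the acyl carbon is held anti to the isopropyl group. The step needs C7 over C5 enolisation, secured by the unhindered methyl group against a methine flanked by two fully substituted carbons and by the weak heterogeneous base, and it needs coupling over carbonyl addition or oligomerisation, for which the bulky biaryl phosphine (fast reductive elimination) and high dilution are chosen.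

Step 12
Reactants: 19 bicyclic ketone silyl ether
Product: 20 4-hydroxydauc-8-en-6-one
Conditions: HF·pyridine, pyridine, THF, 0 °C to rt
Reagents that add atoms: none
Why: Fluoride-mediated Si–O cleavage under pyridine-buffered, non-basic conditions frees the tertiary C4 alcohol without retro-aldol cleavage, dehydration or migration of the β,γ-double bond into conjugation.

Step 13
Reactants: 20 4-hydroxydauc-8-en-6-one
Product: 21 bicyclic diol (C6–OH anti to C4–OH)
Conditions: Me4NBH(OAc)3, AcOH, MeCN, −30 °C to 0 °C
Reagents that add atoms: none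
Why: Hydroxyl-directed (Evans–Saksena) reduction: the C4 hydroxyl exchanges an acetate on boron and the hydride is delivered within the molecule to the carbonyl face that the C4–O bond can reach, which should give the anti 1,3-diol with H6 on the side of C15 and the new hydroxyl trans to C4–OH, while the reagent does not reduce the ketone from outside.

Step 14
Reactants: 21 bicyclic diol
Product: 22 8,9-epoxy diol (epoxide syn to C6–OH)
Conditions: VO(acac)2 (5 mol %), t-BuOOH, CH2Cl2, 0 °C to rt
Reagents that add atoms: tert-butyl hydroperoxide, CC(C)(C)OO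
Why: Vanadium-catalysed hydroxyl-directed epoxidation: the homoallylic C6 hydroxyl binds the vanadium tert-butylperoxo species and delivers oxygen to the face of C8=C9 syn to C6–O, which is also the face remote from C15, setting C8 and C9 together.

Step 15
Reactants: 22 8,9-epoxy diol; 23 4-acetoxybenzoic acid
Product: 24 8,9-epoxy diol 6-(4-acetoxybenzoate)
Conditions: DCC, DMAP, CH2Cl2, rt
Reagents that add atoms: none
Why: Steglich esterification acylates the secondary C6 hydroxyl while the hindered tertiary C4 hydroxyl stays free, and the neutral conditions leave the trisubstituted epoxide and the aryl acetate intact.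

Step 16
Reactants: 24 8,9-epoxy diol 6-(4-acetoxybenzoate)
Product: 25 target
Conditions: pyrrolidine, CH2Cl2, 0 °C
Reagents that add atoms: none
Why: Aminolysis of the aryl acetate by pyrrolidine is far faster than attack on the alkyl 4-hydroxybenzoate or the epoxide, so the phenol is freed selectively to give the target.

**Compound list**

1 | but-2-yn-1-ol | CC#CCO | starting material
2 | sodium 2,2-bis(2-methoxyethoxy)-3-methyl-2,5-dihydro-1,2-oxaaluminol-2-uide (cyclic alkenylaluminate) | CC1=CCO[Al-]1(OCCOC)OCCOC.[Na+] | intermediate
3 | (Z)-3-iodobut-2-en-1-ol | OC/C=C(C)\I | intermediate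
4 | (Z)-1-bromo-3-iodobut-2-ene | BrC/C=C(C)\I | intermediate
5 | (S)-(+)-terpinen-4-ol | CC(C)[C@]1(O)CCC(C)=CC1 | starting material
6 | (S)-1-isopropyl-4-methyl-1-(triethylsilyloxy)cyclohex-3-ene | CC(C)[C@]1(O[Si](CC)(CC)CC)CCC(C)=CC1 | intermediate
7 | alkylborane from 6, boron on C6 (drawn as the monoalkylborane) | CC(C)[C@]1(O[Si](CC)(CC)CC)CCC(C)C(B)C1 | intermediate
8 | (5S)-2-methyl-5-isopropyl-5-(triethylsilyloxy)cyclohexan-1-ol, OH and methyl trans, diastereomer mixture | CC(C)[C@]1(O[Si](CC)(CC)CC)CCC(C)C(O)C1 | intermediate
9 | (5S)-2-methyl-5-isopropyl-5-(triethylsilyloxy)cyclohexan-1-one, C2 epimers | CC(C)[C@]1(O[Si](CC)(CC)CC)CCC(C)C(=O)C1 | intermediate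
10 | (S)-2-methyl-5-isopropyl-5-(triethylsilyloxy)-1-(trimethylsilyloxy)cyclohex-1-ene | CC(C)[C@]1(O[Si](CC)(CC)CC)CCC(C)=C(O[Si](C)(C)C)C1 | intermediate
11 | lithium enolate of 9 (C1=C6) | CC(C)[C@]1(O[Si](CC)(CC)CC)CCC(C)=C(O[Li])C1 | intermediate
12 | (2R,5S)-2-[(Z)-3-iodobut-2-enyl]-2-methyl-5-isopropyl-5-(triethylsilyloxy)cyclohexan-1-one (chain cis to isopropyl) | CC(C)[C@]1(O[Si](CC)(CC)CC)CC[C@](C)(C/C=C(C)\I)C(=O)C1 | intermediate
13 | 6-(trifluoroacetyl) derivative of 12 | CC(C)[C@]1(O[Si](CC)(CC)CC)CC[C@](C)(C/C=C(C)\I)C(=O)C1C(=O)C(F)(F)F | intermediate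
14 | 6-diazo derivative of 12 | CC(C)[C@]1(O[Si](CC)(CC)CC)CC[C@](C)(C/C=C(C)\I)C(=O)C1=[N+]=[N-] | intermediate
15 | ring-contracted cyclopentylidene ketene (C5=C6=O) | CC(C)[C@]1(O[Si](CC)(CC)CC)CC[C@](C)(C/C=C(C)\I)C1=C=O | intermediate
16 | Weinreb amide, C1 and C4 defined, C5 epimers | CC(C)[C@]1(O[Si](CC)(CC)CC)CC[C@](C)(C/C=C(C)\I)C1C(=O)N(C)OC | intermediate
17 | methyl ketone, C5 epimers | CC(C)[C@]1(O[Si](CC)(CC)CC)CC[C@](C)(C/C=C(C)\I)C1C(C)=O | intermediate
18 | 1-{(1R,2R,5R)-2-[(Z)-3-iodobut-2-enyl]-2-methyl-5-isopropyl-5-(triethylsilyloxy)cyclopentyl}ethanone (acetyl cis to C15 and C4–O) | CC(C)[C@]1(O[Si](CC)(CC)CC)CC[C@](C)(C/C=C(C)\I)[C@H]1C(C)=O | intermediate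
19 | bicyclic 6-ketone 4-O-triethylsilyl ether | CC(C)[C@]1(O[Si](CC)(CC)CC)CC[C@]2(C)CC=C(C)CC(=O)[C@H]21 | intermediate
20 | 4-hydroxydauc-8-en-6-one | CC(C)[C@]1(O)CC[C@]2(C)CC=C(C)CC(=O)[C@H]21 | intermediate
21 | bicyclic diol | CC(C)[C@]1(O)CC[C@]2(C)CC=C(C)C[C@H](O)[C@H]21 | intermediate
22 | 8,9-epoxy diol | CC(C)[C@]1(O)CC[C@]2(C)C[C@@H]3O[C@]3(C)C[C@H](O)[C@H]21 | intermediate
23 | 4-acetoxybenzoic acid | CC(=O)Oc1ccc(cc1)C(O)=O | starting material
24 | 8,9-epoxy diol 6-(4-acetoxybenzoate) | CC(C)[C@]1(O)CC[C@]2(C)C[C@@H]3O[C@]3(C)C[C@H](OC(=O)c3ccc(OC(C)=O)cc3)[C@H]21 | intermediate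
25 | target | CC(C)[C@]1(O)CC[C@]2(C)C[C@@H]3O[C@]3(C)C[C@H](OC(=O)c3ccc(O)cc3)[C@H]21 | target

**Step count**

Total: 16 steps (2 for bromide 4, 14 in the main line). Longest linear sequence: 14 steps, from (S)-terpinen-4-ol (steps 3 to 16).

**Steps most likely to fail**

Step 11. Closure of the seven-membered ring is slow, so the alkenylpalladium iodide may be reduced or may add to the C6 carbonyl, and 18 may be enolised towards C5 and lose triethylsilanolate. The fallback sets out from 18 and returns at 19. The enolate would be fixed before the coupling: LiN(SiMe3)2 and Me3SiCl in THF at −78 °C should deprotonate only the C7 methyl group and give the trimethylsilyl enol ether F1. This would then be cyclised without Brønsted base by a Heck-type palladium coupling of the enol silane with the alkenyl iodide through its tin enolate (Pd(OAc)2, P(t-Bu)3, Bu3SnF, toluene, 80 °C), which gives 19.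

Step 10. C5 is formed by uncontrolled protonation in step 9, and its correction relies on enolisation next to a β-silyloxy group, where epimerisation may be too slow or be overtaken by elimination. The fallback sets out from 12 and returns at 18, and it sets C5 by a stereospecific migration instead. Bromination of 12 at C5 with PhNMe3Br3 in THF at 0 °C, the HBr formed equilibrating the product to the equatorial bromide (Br cis to the axial silyloxy group, trans to isopropyl), should give the bromo ketone F2. MeMgBr then adds to the C6 carbonyl at −78 °C to give the bromomagnesium alkoxide F3. On warming in toluene, F3 should undergo the semipinacol ring contraction of a halohydrin magnesium salt: the C6–C1 bond, antiperiplanar to the equatorial C5–Br bond, migrates to C5 with inversion. This gives 18 directly, with H5 cis to isopropyl and no enolisation at C5.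

Step 13. The hindered tertiary hydroxyl may bind boron too slowly, so that the ketone is left or is reduced from outside on the face away from C15, giving the C6 epimer. The fallback sets out from 20 and returns at 21, and it accepts the external attack and then inverts C6. LiBH(s-Bu)3 in THF at −78 °C should give the 6-epimeric diol F4. Mitsunobu esterification of its secondary hydroxyl with 4-nitrobenzoic acid (PPh3, DIAD, toluene) inverts C6 to the 6-(4-nitrobenzoate) F5, and methanolysis (K2CO3, MeOH) gives 21.

**Further compounds**

F1 | step 11 | trimethylsilyl enol ether of 18 (C6=C7) | CC(C)[C@]1(O[Si](CC)(CC)CC)CC[C@](C)(C/C=C(C)\I)[C@H]1C(=C)O[Si](C)(C)C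
F2 | step 10 | 6-bromo derivative of 12, bromine on daucane C5 cis to the silyloxy group | CC(C)[C@]1(O[Si](CC)(CC)CC)CC[C@](C)(C/C=C(C)\I)C(=O)[C@H]1Br
F3 | step 10 | bromomagnesium alkoxide from MeMgBr addition to F2 | CC(C)[C@]1(O[Si](CC)(CC)CC)CC[C@](C)(C/C=C(C)\I)C(C)(O[Mg]Br)[C@H]1Br
F4 | step 13 | 6-epimer of 21 | CC(C)[C@]1(O)CC[C@]2(C)CC=C(C)C[C@@H](O)[C@H]21
F5 | step 13 | 6-(4-nitrobenzoate) of 21 | CC(C)[C@]1(O)CC[C@]2(C)CC=C(C)C[C@H](OC(=O)c3ccc(cc3)[N+](=O)[O-])[C@H]21
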